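**Retrosynthetic overview**

- 9 ⇐ 8 by removal of six O-methyl groups with BBr3; 8 ⇐ 6 + 2 × 7 by Friedel–Crafts C-acylation at C5 and C5′, the only ring C–H bonds.
- 6 ⇐ 5 by six copper-catalysed aryl C–Br → C–OMe exchanges, so that all oxygen is brought in last onto an electron-poor core.
- 5 ⇐ 3 + 4. The feature used: on each benzene ring the oxygen-bearing carbons C2, C4 and C6 are the ones ortho or para to both the bridging CH2 (on C1) and the CH3 (on C3), and the acyl-bearing C5 is meta to both. Alkyl-directed bromination therefore marks the oxygen sites.
- 3 ⇐ 1 + 2 by benzyl–aryl Suzuki coupling. No ring is formed anywhere in the route; both benzene rings are bought as meta-tolyl units.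

Key step: step 3

Remark on the chemistry: the target has no stereocentre and no stereogenic double bond, so no stereocontrol is needed. Ring numbering throughout: C1 carries the bridging CH2, C3 the CH3.

**Route**

Step 1
Reactants: 1 3-methylbenzyl bromide; 2 (3-methylphenyl)boronic acid
Product: 3 bis(3-methylphenyl)methane
Conditions: Pd(PPh3)4 (3 mol %, zerovalent palladium), K2CO3 (2.5 equiv), degassed DME–H2O, 80 °C
Reagents that add atoms: none
Why: Suzuki–Miyaura sp3–sp2 coupling, in which the benzylic C–Br bond adds readily to zerovalent palladium, the benzylpalladium bromide has no β-hydrogen to lose, and transmetallation with the carbonate-activated arylboronic acid followed by reductive elimination should join the two meta-tolyl units through CH2 with the 3,3′-pattern fixed by the starting materials.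

Step 2
Reactants: 3 bis(3-methylphenyl)methane; 4 bromine
Product: 5 bis(2,4,6-tribromo-3-methylphenyl)methane
Conditions: Br2 (6.2 equiv), FeBr3 (10 mol %), CH2Cl2, dark, 0 °C → reflux
Reagents that add atoms: bromine (4), BrBr
Why: Electrophilic aromatic bromination, in which the CH2 on C1 and the CH3 on C3 both direct to C2, C4 and C6, whereas C5 is meta to both alkyl groups and ends up flanked by two bromines, so with about six equivalents of Br2 the reaction should stop at the 2,4,6,2′,4′,6′-hexabromide, and the Lewis acid in the dark keeps the benzylic CH2 free of radical bromination.

Step 3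
Reactants: 5 bis(2,4,6-tribromo-3-methylphenyl)methane
Product: 6 bis(2,4,6-trimethoxy-3-methylphenyl)methane
Conditions: NaOMe (30 equiv, as concentrated solution in MeOH), CuI (10 mol % per C–Br, monovalent copper), 1,10-phenanthroline (20 mol % per C–Br), DMF–MeOH, degassed, Ar, sealed vessel, 100–110 °C
Reagents that add atoms: sodium methoxide, [Na+].[O-]C
Why: CuI and excess NaOMe should form a phenanthroline-bound methoxide complex of monovalent copper (in equilibrium with sodium dimethoxycuprate), which adds oxidatively to an aryl C–Br bond to give a trivalent arylcopper methoxide and releases the aryl methyl ether by C–O reductive elimination, after which NaOMe regenerates the monovalent copper methoxide; this cycle has to run six times on each molecule. The closest known reaction type is the Ullmann-type copper-catalysed methoxylation of aryl bromides with NaOMe in DMF–MeOH, the usual conversion of 1,3,5-tribromoarenes into phloroglucinol trimethyl ethers. No ring is closed and no stereocentre is created; six aryl C–O bonds are formed. No positional selectivity is asked of the step, because step 2 has put every bromine where an oxygen is wanted and C5/C5′ carry hydrogen; what is needed is C–O formation in preference to hydrodebromination, and full conversion at the crowded C2/C2′ (between CH2 and CH3) and C6/C6′ positions. The high methoxide concentration, methanol as cosolvent to keep the copper methoxide dissolved, and the chelating ligand, which should speed the productive reductive elimination relative to reduction, are chosen for this, and each remaining bromine keeps its ring electron-poor enough for further oxidative addition. Oxygen is excluded because the doubly benzylic CH2, acidified by the bromoarene rings, could otherwise be autoxidised to the benzophenone under base.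

Step 4
Reactants: 6 bis(2,4,6-trimethoxy-3-methylphenyl)methane; 7 butanoyl chloride
Product: 8 bis(5-butanoyl-2,4,6-trimethoxy-3-methylphenyl)methane
Conditions: butanoyl chloride (2.6 equiv), TiCl4 (2.6 equiv), CH2Cl2, −30 °C → 0 °C (6 added slowly to the preformed acyl chloride–TiCl4 complex); ice-water quench
Reagents that add atoms: butanoyl chloride (7), CCCC(=O)Cl
Why: Friedel–Crafts acylation, in which C5–H is the only aromatic C–H of each ring and lies ortho to two methoxy groups and para to the third, so the TiCl4-activated acyl chloride should attack there at low temperature, the new ketone deactivates its ring against a second attack or ipso substitution, and any chelation-driven loss of a methyl group next to the ketone is harmless because step 5 removes all six.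

Step 5
Reactants: 8 bis(5-butanoyl-2,4,6-trimethoxy-3-methylphenyl)methane
Product: 9 methylene-bis-methylphlorobutyrophenone
Conditions: BBr3 (10 equiv), CH2Cl2, −78 °C → rt; then ice-water
Reagents that add atoms: none
Why: Lewis-acid cleavage of aryl methyl ethers, in which BBr3 binds each methoxy oxygen and bromide attacks the methyl carbon (SN2) to release bromomethane, the methoxy groups ortho to the ketone being helped by chelation and the crowded 2-methoxy groups by their out-of-plane twist, while the aryl ketones and the diarylmethane should survive and aqueous work-up should liberate the six phenols.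

**Compound list**

1 | 3-methylbenzyl bromide | Cc1cccc(CBr)c1 | starting material
2 | (3-methylphenyl)boronic acid | Cc1cccc(B(O)O)c1 | starting material
3 | bis(3-methylphenyl)methane | Cc1cccc(Cc2cccc(C)c2)c1 | intermediate
4 | bromine | BrBr | starting material
5 | bis(2,4,6-tribromo-3-methylphenyl)methane | Cc1c(Br)cc(Br)c(Cc2c(Br)cc(Br)c(C)c2Br)c1Br | intermediate
6 | bis(2,4,6-trimethoxy-3-methylphenyl)methane | COc1cc(OC)c(Cc2c(OC)cc(OC)c(C)c2OC)c(OC)c1C | intermediate
7 | butanoyl chloride | CCCC(=O)Cl | starting material
8 | bis(5-butanoyl-2,4,6-trimethoxy-3-methylphenyl)methane | CCCC(=O)c1c(OC)c(C)c(OC)c(Cc2c(OC)c(C)c(OC)c(C(=O)CCC)c2OC)c1OC | intermediate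
9 | methylene-bis-methylphlorobutyrophenone (bis(5-butanoyl-2,4,6-trihydroxy-3-methylphenyl)methane) | CCCC(=O)c1c(O)c(C)c(O)c(Cc2c(O)c(C)c(O)c(C(=O)CCC)c2O)c1O | target

**Step count**

Total steps: 5. Longest linear sequence: 5 steps (from 1 or 2 to 9).

**Steps most likely to fail**

Step 3 (key step). Reduction of C–Br to C–H may compete with C–O bond formation at the crowded C2/C2′ and C6/C6′ positions, and the exchange may stall as each ring grows electron-rich; either would leave under-oxygenated ethers that are hard to separate. Base-mediated autoxidation at the CH2 is a second path of loss. The fallback sets out again from 5 and replaces the cuprate substitution by palladium-catalysed C–O cross-coupling with methanol: Pd2(dba)3 (zerovalent palladium), the bulky biarylphosphine tBuBrettPhos, NaOtBu and MeOH in 1,4-dioxane at 50–80 °C. This is a different bond-forming manifold: oxidative addition and reductive elimination at palladium with a ligand designed to outrun β-hydride loss from the methoxide complex, run at a much lower temperature at which the CH2 is less exposed to base. It makes no new compound and comes back to the route at 6.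

Step 2. Positional and stoichiometric control may be lost: a further bromine may enter at C5, substitution at the buttressed C2 may stay incomplete, or acid may scramble the benzyl–aryl bond, giving poorly soluble bromide mixtures. The fallback sets out from 3 and lets a temporary amino group at C5 both block that carbon and direct the three brominations.

- Iridium-catalysed C–H borylation ([Ir(OMe)(cod)]2, 4,4′-di-tert-butyl-2,2′-bipyridine, B2pin2, THF, 80 °C) should, for steric reasons, touch only C5 and C5′ and give bis[3-methyl-5-(4,4,5,5-tetramethyl-1,3,2-dioxaborolan-2-yl)phenyl]methane F1.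
- Amination of the boronate (MeONH2, n-BuLi, THF, −78 °C → 60 °C) should give bis(3-amino-5-methylphenyl)methane F2.
- Br2 in AcOH at room temperature should brominate the two positions ortho and the one para to each amino group, which are C4, C6 and C2, giving bis(3-amino-2,4,6-tribromo-5-methylphenyl)methane F3.
- Diazotisation (NaNO2, H2SO4, AcOH, 0 °C) should give the bis(diazonium) hydrogensulfate of bis(2,4,6-tribromo-3-methylphenyl)methane F4, which is not isolated; H3PO2 replaces both diazonium groups by hydrogen.

The fallback comes back to the route at 5.

Step 4. The methylene bridge may fragment under acid: ipso attack of the acylium ion or a proton at C1, loss of a trimethoxybenzyl cation and its re-addition at free C5 positions would scramble the diarylmethane into oligomers before acylation is complete. The fallback sets out from 6 and avoids strong acid altogether.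

- NBS (2.1 equiv) in MeCN at 0 °C should brominate the only free ring positions and give bis(5-bromo-2,4,6-trimethoxy-3-methylphenyl)methane F5.
- Bromine–lithium exchange with n-BuLi in THF at −78 °C should give bis(5-lithio-2,4,6-trimethoxy-3-methylphenyl)methane F6, which is not isolated.
- Addition of butanal and a water quench should give bis[5-(1-hydroxybutyl)-2,4,6-trimethoxy-3-methylphenyl]methane F7, as a mixture of diastereomers that does not matter.
- Dess–Martin periodinane in CH2Cl2 at room temperature should oxidise both carbinols.

The fallback comes back to the route at 8.

**Further compounds**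

F0 | step 3 | none | none
F1 | step 2 | bis[3-methyl-5-(4,4,5,5-tetramethyl-1,3,2-dioxaborolan-2-yl)phenyl]methane | Cc1cc(Cc2cc(C)cc(B3OC(C)(C)C(C)(C)O3)c2)cc(B2OC(C)(C)C(C)(C)O2)c1
F2 | step 2 | bis(3-amino-5-methylphenyl)methane | Cc1cc(N)cc(Cc2cc(C)cc(N)c2)c1
F3 | step 2 | bis(3-amino-2,4,6-tribromo-5-methylphenyl)methane | Cc1c(Br)c(N)c(Br)c(Cc2c(Br)c(N)c(Br)c(C)c2Br)c1Br
F4 | step 2 | bis(diazonium) hydrogensulfate of bis(2,4,6-tribromo-3-methylphenyl)methane (diazonium groups on C5 and C5′) | Cc1c(Br)c([N+]#N)c(Br)c(Cc2c(Br)c([N+]#N)c(Br)c(C)c2Br)c1Br.OS(=O)(=O)[O-].OS(=O)(=O)[O-]
F5 | step 4 | bis(5-bromo-2,4,6-trimethoxy-3-methylphenyl)methane | Cc1c(OC)c(Br)c(OC)c(Cc2c(OC)c(Br)c(OC)c(C)c2OC)c1OC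
F6 | step 4 | bis(5-lithio-2,4,6-trimethoxy-3-methylphenyl)methane | Cc1c(OC)c([Li])c(OC)c(Cc2c(OC)c([Li])c(OC)c(C)c2OC)c1OC
F7 | step 4 | bis[5-(1-hydroxybutyl)-2,4,6-trimethoxy-3-methylphenyl]methane (mixture of diastereomers) | CCCC(O)c1c(OC)c(C)c(OC)c(Cc2c(OC)c(C)c(OC)c(C(O)CCC)c2OC)c1OC
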